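## The problem

The target 15 is an achiral, fully O-methylated flavonol: a chromen-4-one with methoxy groups on C5, C6, C7 and C8 of ring A, a methoxy group on C3, and a 2,4-dimethoxyphenyl ring B on C2. Ring A is hexasubstituted, so it has to come from an arene that already carries four contiguous oxygens and leaves two adjacent positions for O1 and C4. Ring C must be closed so that oxygen ends up on both C3 and C4; adding the C3 oxygen after the pyranone exists would mean a C-H oxidation on a crowded, electron-rich system. The target has no stereocentre. A route through a chromanone creates C2 and C3 stereocentres, but C3 is alpha to the ketone and settles trans to the C2 aryl group, and both centres vanish on dehydrogenation, so no stereocontrol is needed. The sensitive groups are the aryl methyl ethers (the C5 methoxy peri to the carbonyl is lost first to Lewis or hydrohalic acids), the acid-labile 2,4-dimethoxybenzylic C2-O1 ether of any saturated ring C intermediate, and any aldehyde alpha to that ether, which enolises easily and can lose the aryloxide. The enabling feature is that C3 and C4 are adjacent and both oxygenated: the 3-methoxy-4-one is the enol ether of a 3,4-dione, one oxidation level above an acyloin, and an acyloin can be made by joining two aldehyde carbons with umpolung of one.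

## Retrosynthesis

**15 to 14.** The O-CH3 bond at C3 is cut. It is the only non-aromatic methyl ether, and removing it exposes flavonol 14, the enol of a 3,4-dione. The forward step is alkylation of the single acidic hydroxyl of 14.

**14 to 12.** Two hydrogens are added across C2=C3, leading through the transient dione 13 to the trans-3-hydroxychroman-4-one 12. No skeletal bond changes, but the 3,4-dioxygenation becomes an acyloin. The forward step needs an oxidant that spares two electron-rich rings and the C5 methoxy group.

**12 to 11.** The C3-C4 bond is cut, giving dialdehyde 11.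
- Against its neighbours: cutting O1-C2 or C2-C3 leads to the classical oxidative-cyclisation and acyl-transfer routes to flavonols. These need either epoxidation chemistry that a C5 oxygen tends to divert toward five-membered rings, or hot, strongly basic conditions.
- In its favour: both oxygenated carbons arrive as aldehydes of the same oxidation level, and ring A needs only a formyl group at its one free position.
- Simplification: ring C and one stereocentre are removed.
- Demands on the forward step: a carbene-catalysed crossed benzoin closing a six-membered ring, which must outrun three diversions. These are intermolecular benzoin, base-induced aldol closure of the acidic C2-H onto the aryl aldehyde, and loss of the aryloxide from the carbene adduct of the aliphatic aldehyde.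
- Measures taken: 11 is made under amine-free, buffered conditions and used at once; the carbene is a small thiazolylidene; the base is weak and substoichiometric. Either aldehyde may act as donor, because both acyloin regioisomers share one enediol and converge on 12.

**11 to 9 via 10.** These are oxidation-level changes only. Diol 10 comes from ester aldehyde 9, the stable, storable form of the chain. Reducing both carbonyls and oxidising both alcohols costs two steps but avoids a selective partial reduction of an ester next to an aldehyde.

**9 to 5 + 8.** The benzylic C2-O1 bond is cut, dividing the molecule into a ring A phenol 5 and a ring B alcohol 8 of similar size. A Mitsunobu reaction is preferred to base-mediated alkylation because 9 has an acidic C-H next to a formyl group and would be exposed to aldol closure under carbonate. The forward step needs only ether formation; configuration is irrelevant.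

**8 to 6 + 7.** The C2-C1' bond is cut. Friedel-Crafts hydroxyalkylation of 1,3-dimethoxybenzene 6 with ethyl glyoxylate 7 gives the 2,4-pattern directly, since C4 of 6 is the doubly activated, unhindered site. Glyoxylate supplies C2 and C3 with their oxygens.

**5 to 4 to 1.** The formyl C4-C4a bond is cut, then the C8a-O bond. Phenol 4 has one free position, ortho to the hydroxyl, so ortho-formylation can give only 5. Phenol 4 comes from 1,2,3,4-tetramethoxybenzene 1 by ortho-lithiation (via 2), borylation (via 3) and oxidation; the two ring hydrogens of 1 are equivalent.

## Roads not taken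

**Alternative 1:** Ring B is cut at C1'-C2' and C5'-C6'.
- Forward step: thermal Diels-Alder reaction of 2-ethynyl-3,5,6,7,8-pentamethoxychromen-4-one A1 with 1,1-dimethoxy-3-(trimethylsilyloxy)buta-1,3-diene A2. Loss of methanol and of the silyl group aromatises the adduct to the phenol 2-(4-hydroxy-2-methoxyphenyl)-3,5,6,7,8-pentamethoxychromen-4-one A3; one more methylation gives 15.
- Merits: the polarisation of A2 (nucleophilic CH2 terminus) and of the ynone terminus of A1 fixes the ring B pattern, and the free 4'-hydroxyl of A3 would allow analogues.
- Weak points: ring B is the simplest part of 15 and is available as 6, so the key step is spent on the easy ring. The fully substituted ring A and the oxygenated ring C are all moved into A1, which needs its own chromone synthesis and alkynylation. The chromone C2=C3 bond is a competing acceptor, and A2 is hydrolytically fragile.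
- Comparison: this road is better where a differentiated 4'-oxygen is wanted. The chosen plan cannot distinguish the methoxy groups, but 15 does not need that, and it builds ring C together with both of its oxygens from purchasable arenes.

**Alternative 2:** Ring C is cut at C4a-C4, C3-C4 and O1-C2, with carbon monoxide as C4.
- Forward step: 2-iodo-3,4,5,6-tetramethoxyphenol A4, 1-ethynyl-2,4-dimethoxybenzene A5 and CO react with PdCl2(PPh3)2 in diethylamine to give 2-(2,4-dimethoxyphenyl)-5,6,7,8-tetramethoxychromen-4-one A6.
- Merits: this is the most convergent road. A4 would come from 4 in one iodination, and the chromone is reached in fewer steps than in the chosen plan.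
- Weak points: A6 has no oxygen at C3, so a C3-H hydroxylation (metalation-borate oxidation or enone epoxidation) and a methylation must follow to reach 14 and 15. Oxidative addition of zerovalent palladium to the di-ortho-substituted, electron-rich iodide A4 is slow, so non-carbonylative coupling and 5-exo closure to an aurone can compete with the 6-endo path. CO under pressure is needed.
- Comparison: even with the two extra steps this road is about three steps shorter. The chosen plan sets against this that the C3 oxygen, which defines the flavonol, is built into the ring-forming step and not added by late C-H oxidation, and that no step depends on a regiochemical competition.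

**Alternative 3:** Ring A is cut at C8-C8a and traced to a four-carbon unit.
- Forward step: dimethyl squarate A7 takes up the C5-metalated form of 2-(2,4-dimethoxyphenyl)-3-methoxy-4H-pyran-4-one A8 to give 5-(1-hydroxy-2,3-dimethoxy-4-oxocyclobut-2-en-1-yl)-2-(2,4-dimethoxyphenyl)-3-methoxy-4H-pyran-4-one A9. Heating A9 in xylene opens the ring to a dienylketene that closes onto the pyranone C6-H, giving the hydroquinone 2-(2,4-dimethoxyphenyl)-5,8-dihydroxy-3,6,7-trimethoxychromen-4-one A10; two methylations give 15.
- Merits: the hexasubstituted ring A is assembled with full regiocontrol without a polyoxygenated arene, and the 5- and 8-hydroxyls of A10 could be differentiated.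
- Weak points: A8 needs several steps and a selective C5 metalation of a pyranone that is a Michael acceptor with a competing C6-H. A10 is air-sensitive. Its chelated 5-hydroxyl is the hardest flavone hydroxyl to methylate.
- Comparison: this road is superior if the ring A pattern could not be bought or if partially methylated congeners were wanted. For 15, ring A is available as 1, and the chosen plan reaches it in fewer and more predictable steps.

Key step: step 7

Assumption: compounds 8 to 13 are racemic; one enantiomer is drawn for bookkeeping and the descriptors refer to that drawing.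

## Route

Step 1
Reactants: 1 1,2,3,4-tetramethoxybenzene
Product: 4 2,3,4,5-tetramethoxyphenol, via aryllithium 2 (not isolated), via lithium aryltrimethoxyborate 3 (not isolated)
Conditions: n-BuLi, TMEDA, THF, 0 °C to rt; B(OMe)3, −78 °C to rt; AcOH, 30% aq. H2O2, 0 °C to rt
Reagents that add atoms: hydrogen peroxide, OO
Why: Directed ortho-metalation; both ring hydrogens of 1 are ortho to a methoxy group and equivalent by symmetry, so a single aryllithium forms, and borylation followed by oxidative aryl migration from boron to oxygen (boronate oxidation) should give the phenol.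

Step 2
Reactants: 4 2,3,4,5-tetramethoxyphenol
Product: 5 2-hydroxy-3,4,5,6-tetramethoxybenzaldehyde
Conditions: MgCl2, Et3N, (CH2O)n, THF, reflux
Reagents that add atoms: paraformaldehyde (as formaldehyde), C=O
Why: Magnesium-mediated ortho-formylation (Casnati-Skattebøl); the magnesium phenoxide delivers formaldehyde to the only unsubstituted carbon, which is ortho to the hydroxyl, and a second formaldehyde oxidises the benzylic alkoxide by hydride transfer, so only 5 can form.

Step 3
Reactants: 6 1,3-dimethoxybenzene; 7 ethyl glyoxylate
Product: 8 ethyl 2-(2,4-dimethoxyphenyl)-2-hydroxyacetate (racemic, S drawn)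
Conditions: 7 (1.2 equiv, toluene solution), Yb(OTf)3 (10 mol%), CH2Cl2, rt
Reagents that add atoms: none
Why: Friedel-Crafts hydroxyalkylation; the Lewis-acid-activated aldehyde attacks C4 of 6 (para to one methoxy, ortho to the other), and the adjacent ester destabilises the benzylic cation and so holds back a second arylation; the new stereocentre forms without control and 8 is racemic.

Step 4
Reactants: 5 2-hydroxy-3,4,5,6-tetramethoxybenzaldehyde; 8 ethyl 2-(2,4-dimethoxyphenyl)-2-hydroxyacetate
Product: 9 ethyl 2-(2,4-dimethoxyphenyl)-2-(2-formyl-3,4,5,6-tetramethoxyphenoxy)acetate (racemic, R drawn)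
Conditions: PPh3, DIAD, toluene, 0 °C to rt
Reagents that add atoms: none
Why: Mitsunobu etherification; the ortho-formyl phenol is acidic enough to protonate the betaine, and the alkoxyphosphonium of an alpha-hydroxy ester is displaced readily at the activated benzylic carbon; inversion is irrelevant for a racemate, and the neutral medium avoids base-induced aldol closure of 9 onto its own formyl group.

Step 5
Reactants: 9 ethyl 2-(2,4-dimethoxyphenyl)-2-(2-formyl-3,4,5,6-tetramethoxyphenoxy)acetate
Product: 10 2-(2,4-dimethoxyphenyl)-2-[2-(hydroxymethyl)-3,4,5,6-tetramethoxyphenoxy]ethan-1-ol (racemic, R drawn)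
Conditions: LiAlH4, THF, 0 °C; aqueous NaOH work-up
Reagents that add atoms: none
Why: Hydride reduction; LiAlH4 should reduce the ester to the primary alcohol and the aryl aldehyde to the benzylic alcohol in one operation, leaving the aryl ethers and the stereocentre untouched.

Step 6
Reactants: 10 2-(2,4-dimethoxyphenyl)-2-[2-(hydroxymethyl)-3,4,5,6-tetramethoxyphenoxy]ethan-1-ol
Product: 11 2-[1-(2,4-dimethoxyphenyl)-2-oxoethoxy]-3,4,5,6-tetramethoxybenzaldehyde (racemic, R drawn)
Conditions: Dess-Martin periodinane (2.6 equiv), NaHCO3, CH2Cl2, 0 °C to rt; short silica filtration, used at once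
Reagents that add atoms: none
Why: Dess-Martin oxidation of a benzylic and a primary alcohol to the two aldehydes without over-oxidation; the bicarbonate-buffered, amine-free medium is chosen because the alpha-aryl-alpha-aryloxy aldehyde enolises easily.

Step 7
Reactants: 11 2-[1-(2,4-dimethoxyphenyl)-2-oxoethoxy]-3,4,5,6-tetramethoxybenzaldehyde
Product: 12 trans-2-(2,4-dimethoxyphenyl)-3-hydroxy-5,6,7,8-tetramethoxychroman-4-one (racemic, 2R,3R drawn)
Conditions: 3-benzyl-5-(2-hydroxyethyl)-4-methylthiazolium chloride (20 mol%), Et3N (40 mol%), degassed t-BuOH, 40 °C, argon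
Reagents that add atoms: none
Why: Carbene-catalysed intramolecular crossed benzoin reaction, the dialdehyde counterpart of the known closures of 2-(2-oxoalkoxy)benzaldehydes to 3-hydroxychroman-4-ones. The thiazol-2-ylidene released by Et3N adds to one aldehyde, proton transfer gives the Breslow intermediate, and its nucleophilic carbon attacks the other aldehyde in a 6-exo-trig closure that forms C3-C4 and ring C; loss of the carbene releases the acyloin. Addition to the aryl aldehyde should be favoured because the aliphatic aldehyde is doubly substituted at its alpha carbon, and this direction gives 12 directly; if the aliphatic aldehyde is the donor, the isomeric 4-hydroxychroman-3-one should drift to 12 through the shared enediol, since only 12 has its carbonyl conjugated to ring A. The new C3 stereocentre is under thermodynamic control: it is alpha to the ketone and should epimerise through the enediol to place hydroxyl and aryl group trans-diequatorial, though either isomer serves the next step. The selectivity needed is ring closure ahead of aryloxide loss from the aliphatic Breslow intermediate, ahead of base-induced aldol closure to a dihydrobenzofuranol and ahead of intermolecular benzoin; the short tether, a small nucleophilic carbene, substoichiometric weak base and exclusion of air are chosen to secure it.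

Step 8
Reactants: 12 trans-2-(2,4-dimethoxyphenyl)-3-hydroxy-5,6,7,8-tetramethoxychroman-4-one
Product: 14 2-(2,4-dimethoxyphenyl)-3-hydroxy-5,6,7,8-tetramethoxy-4H-chromen-4-one, via chromane-3,4-dione 13 (not isolated)
Conditions: I2 (1.1 equiv), KOAc, AcOH, 100 °C
Reagents that add atoms: none
Why: Classical iodine-acetate dehydrogenation of a dihydroflavonol; enolisation of the acyloin toward C3, iodination and loss of HI should give dione 13, which tautomerises to the aromatic 3-hydroxychromenone; KOAc buffers the HI that would otherwise attack the C5 methoxy group, and both stereocentres disappear.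

Step 9
Reactants: 14 2-(2,4-dimethoxyphenyl)-3-hydroxy-5,6,7,8-tetramethoxy-4H-chromen-4-one
Product: 15 2-(2,4-dimethoxyphenyl)-3,5,6,7,8-pentamethoxy-4H-chromen-4-one
Conditions: Me2SO4, K2CO3, acetone, reflux
Reagents that add atoms: dimethyl sulfate, COS(=O)(=O)OC
Why: Williamson O-methylation; the 3-hydroxyl of a flavonol is an acidic enol, is the only free hydroxyl in 14 and should be alkylated cleanly under carbonate to give the target.

## Compound list

1 | 1,2,3,4-tetramethoxybenzene | COc1ccc(OC)c(OC)c1OC | starting material
2 | (2,3,4,5-tetramethoxyphenyl)lithium | [Li]c1cc(OC)c(OC)c(OC)c1OC | intermediate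
3 | lithium trimethoxy(2,3,4,5-tetramethoxyphenyl)borate | [Li+].CO[B-](OC)(OC)c1cc(OC)c(OC)c(OC)c1OC | intermediate
4 | 2,3,4,5-tetramethoxyphenol | COc1cc(O)c(OC)c(OC)c1OC | intermediate
5 | 2-hydroxy-3,4,5,6-tetramethoxybenzaldehyde | COc1c(O)c(C=O)c(OC)c(OC)c1OC | intermediate
6 | 1,3-dimethoxybenzene | COc1cccc(OC)c1 | starting material
7 | ethyl glyoxylate | CCOC(=O)C=O | starting material
8 | ethyl 2-(2,4-dimethoxyphenyl)-2-hydroxyacetate (racemic, S drawn) | CCOC(=O)[C@@H](O)c1ccc(OC)cc1OC | intermediate
9 | ethyl 2-(2,4-dimethoxyphenyl)-2-(2-formyl-3,4,5,6-tetramethoxyphenoxy)acetate (racemic, R drawn) | CCOC(=O)[C@H](Oc1c(C=O)c(OC)c(OC)c(OC)c1OC)c1ccc(OC)cc1OC | intermediate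
10 | 2-(2,4-dimethoxyphenyl)-2-[2-(hydroxymethyl)-3,4,5,6-tetramethoxyphenoxy]ethan-1-ol (racemic, R drawn) | OC[C@H](Oc1c(CO)c(OC)c(OC)c(OC)c1OC)c1ccc(OC)cc1OC | intermediate
11 | 2-[1-(2,4-dimethoxyphenyl)-2-oxoethoxy]-3,4,5,6-tetramethoxybenzaldehyde (racemic, R drawn) | O=C[C@H](Oc1c(C=O)c(OC)c(OC)c(OC)c1OC)c1ccc(OC)cc1OC | intermediate
12 | trans-2-(2,4-dimethoxyphenyl)-3-hydroxy-5,6,7,8-tetramethoxychroman-4-one (racemic, 2R,3R drawn) | COc1ccc([C@H]2Oc3c(OC)c(OC)c(OC)c(OC)c3C(=O)[C@@H]2O)c(OC)c1 | intermediate
13 | 2-(2,4-dimethoxyphenyl)-5,6,7,8-tetramethoxychromane-3,4-dione (racemic, R drawn) | COc1ccc([C@H]2Oc3c(OC)c(OC)c(OC)c(OC)c3C(=O)C2=O)c(OC)c1 | intermediate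
14 | 2-(2,4-dimethoxyphenyl)-3-hydroxy-5,6,7,8-tetramethoxy-4H-chromen-4-one | COc1ccc(-c2oc3c(OC)c(OC)c(OC)c(OC)c3c(=O)c2O)c(OC)c1 | intermediate
15 | 2-(2,4-dimethoxyphenyl)-3,5,6,7,8-pentamethoxy-4H-chromen-4-one | COc1ccc(-c2oc3c(OC)c(OC)c(OC)c(OC)c3c(=O)c2OC)c(OC)c1 | target

## Step count and risks

Total step count: 9. Longest linear sequence: 8 steps (steps 1, 2, 4, 5, 6, 7, 8, 9 from 1); the ring B branch (step 3) joins at step 4.

**Step 7 (key step).**
- Most likely failure: the carbene adds to the aliphatic aldehyde and the adduct expels the aryloxide (internal redox to an acyl azolium, then acyl transfer), because the aryl aldehyde is flanked by two ortho oxygens and is slow to accept the carbene. Base-induced 5-exo aldol closure of the acidic C2-H onto the aryl aldehyde is a second drain.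
- Fallback: it sets out from 11 and returns at 12, replacing umpolung by reductive coupling. SmI2 in THF/t-BuOH at −78 °C should join the two aldehyde carbons by intramolecular pinacol coupling, forming the same C3-C4 bond and giving 2-(2,4-dimethoxyphenyl)-5,6,7,8-tetramethoxychromane-3,4-diol F1 (racemic; 2,3-trans-3,4-cis drawn, isomer composition immaterial). 2-Iodoxybenzoic acid (1 equiv) in DMSO, which does not cleave 1,2-diols, should oxidise the benzylic C4 carbinol first and give 12; any further oxidation only anticipates step 8.

**Step 6.**
- Most likely failure: enolisation of the newly formed aliphatic aldehyde and aldol closure onto the aryl aldehyde during oxidation or isolation, or incomplete oxidation through a cyclic hemiacetal.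
- Fallback: it sets out from 9 and returns at 11; the aryl aldehyde is masked and never reduced. HC(OMe)3 with catalytic pyridinium p-toluenesulfonate in MeOH should convert 9 into ethyl 2-(2,4-dimethoxyphenyl)-2-[2-(dimethoxymethyl)-3,4,5,6-tetramethoxyphenoxy]acetate F2. i-Bu2AlH in toluene at −78 °C should stop at the chelated hemiacetal stage of the alpha-aryloxy ester and give 2-(2,4-dimethoxyphenyl)-2-[2-(dimethoxymethyl)-3,4,5,6-tetramethoxyphenoxy]acetaldehyde F3. Dilute aqueous oxalic acid in THF at rt should hydrolyse the electron-rich aryl acetal to 11 directly before step 7.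

**Step 4.**
- Most likely failure: slow displacement at a hindered secondary carbon by a di-ortho-substituted phenol, so that alkylation of the reduced azodicarboxylate takes over.
- Fallback: it sets out from 8 (with 5) and returns at 9, using an isolated electrophile. CBr4/PPh3 in CH2Cl2 at 0 °C should convert 8 into ethyl 2-bromo-2-(2,4-dimethoxyphenyl)acetate F4. Phenol 5 is then alkylated with F4 using Cs2CO3 in MeCN at 0 °C to rt, kept cold so that 9 does not undergo aldol closure.

**Step 8.**
- Most likely failure: electrophilic iodination of ring B at C5', or acid-induced opening at the 2,4-dimethoxybenzylic C2-O1 bond in hot acetic acid.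
- Fallback: it sets out from 12 and returns at 14, oxidising the carbinol as an alcohol. Dess-Martin periodinane with NaHCO3 in CH2Cl2 at rt should give dione 13, which tautomerises to 14 on work-up or with a trace of Et3N. No new compound is involved.

**Step 3.**
- Most likely failure: ionisation of the electron-rich benzylic alcohol of 8 under the Lewis acid and a second arylation by 6.
- Fallback: it sets out from 6 and returns at 8. Friedel-Crafts acylation of 6 with ethyl chlorooxoacetate (AlCl3, CH2Cl2, −10 °C) should give ethyl 2-(2,4-dimethoxyphenyl)-2-oxoacetate F5, which is deactivated toward further substitution. NaBH4 in EtOH at 0 °C then reduces the ketone to 8.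

## Further compounds

F1 | step 7 | 2-(2,4-dimethoxyphenyl)-5,6,7,8-tetramethoxychromane-3,4-diol (racemic, 2,3-trans-3,4-cis drawn) | COc1ccc([C@H]2Oc3c(OC)c(OC)c(OC)c(OC)c3[C@H](O)[C@@H]2O)c(OC)c1
F2 | step 6 | ethyl 2-(2,4-dimethoxyphenyl)-2-[2-(dimethoxymethyl)-3,4,5,6-tetramethoxyphenoxy]acetate (racemic, R drawn) | CCOC(=O)[C@H](Oc1c(C(OC)OC)c(OC)c(OC)c(OC)c1OC)c1ccc(OC)cc1OC
F3 | step 6 | 2-(2,4-dimethoxyphenyl)-2-[2-(dimethoxymethyl)-3,4,5,6-tetramethoxyphenoxy]acetaldehyde (racemic, R drawn) | O=C[C@H](Oc1c(C(OC)OC)c(OC)c(OC)c(OC)c1OC)c1ccc(OC)cc1OC
F4 | step 4 | ethyl 2-bromo-2-(2,4-dimethoxyphenyl)acetate (racemic, S drawn) | CCOC(=O)[C@@H](Br)c1ccc(OC)cc1OC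
F5 | step 3 | ethyl 2-(2,4-dimethoxyphenyl)-2-oxoacetate | CCOC(=O)C(=O)c1ccc(OC)cc1OC
F0 | step 8 | none | none
A1 | alternative 1 | 2-ethynyl-3,5,6,7,8-pentamethoxy-4H-chromen-4-one | C#Cc1oc2c(OC)c(OC)c(OC)c(OC)c2c(=O)c1OC
A2 | alternative 1 | 1,1-dimethoxy-3-(trimethylsilyloxy)buta-1,3-diene | COC(OC)=CC(=C)O[Si](C)(C)C
A3 | alternative 1 | 2-(4-hydroxy-2-methoxyphenyl)-3,5,6,7,8-pentamethoxy-4H-chromen-4-one | COc1cc(O)ccc1-c1oc2c(OC)c(OC)c(OC)c(OC)c2c(=O)c1OC
A4 | alternative 2 | 2-iodo-3,4,5,6-tetramethoxyphenol | COc1c(O)c(I)c(OC)c(OC)c1OC
A5 | alternative 2 | 1-ethynyl-2,4-dimethoxybenzene | C#Cc1ccc(OC)cc1OC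
A6 | alternative 2 | 2-(2,4-dimethoxyphenyl)-5,6,7,8-tetramethoxy-4H-chromen-4-one | COc1ccc(-c2cc(=O)c3c(OC)c(OC)c(OC)c(OC)c3o2)c(OC)c1
A7 | alternative 3 | dimethyl squarate (3,4-dimethoxycyclobut-3-ene-1,2-dione) | COC1=C(OC)C(=O)C1=O
A8 | alternative 3 | 2-(2,4-dimethoxyphenyl)-3-methoxy-4H-pyran-4-one | COc1ccc(-c2occc(=O)c2OC)c(OC)c1
A9 | alternative 3 | 5-(1-hydroxy-2,3-dimethoxy-4-oxocyclobut-2-en-1-yl)-2-(2,4-dimethoxyphenyl)-3-methoxy-4H-pyran-4-one (racemic, one enantiomer drawn) | COc1ccc(-c2occ([C@@]3(O)C(=O)C(OC)=C3OC)c(=O)c2OC)c(OC)c1
A10 | alternative 3 | 2-(2,4-dimethoxyphenyl)-5,8-dihydroxy-3,6,7-trimethoxy-4H-chromen-4-one | COc1ccc(-c2oc3c(O)c(OC)c(OC)c(O)c3c(=O)c2OC)c(OC)c1
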